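**Plan**
Numbering (guaiane): ring A = C1–C5 (C3 ketone, C4=C5, methyl C15 on C4). Ring B = C1, C5–C10 (C11 on C7, ester oxygen on C8, methyl C14 on C10).
Retrosynthesis: the acyl groups come off O8 and O11, and the C4=C5 enone is traced back to its ketal-protected C1=C5 isomer. C11 is cut back to a C7 methyl ester and C8–OH to a ketone, and the central cut then severs C6–C7 and C9–C10.
Enabling feature: C7–C8–C9 is a three-carbon unit with acyl-level C11 on C7 and oxygen on C8, which is a siloxyvinyl diazoacetate. Its neighbours C6 and C10 are the ends of the diene C6=C5–C1=C10, which ring A holds s-cis as two exocyclic alkenes.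
Forward: ring A is bought as 2-methylcyclopentenone, so C15 is present from the start. This breaks the near-symmetry of ring A, so C4=C5 is later the only stable enone position. Five steps give the diene, one (4+3) operation closes ring B, and six functional-group steps finish.
Stereochemistry: C10 comes from the chiral dirhodium catalyst and is relayed by the Cope step. C7 and C8 are set together by a cis-selective transfer hydrogenation with dynamic kinetic resolution. C1 is set by equilibration at the γ-position of the enone, and the racemic C4 centre carried along is erased at the end.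

Key step: step 8

Assumption: the facial sense of Rh2(R-PTAD)4 (step 8) and of the (R,R)-TsDPEN ruthenium catalyst (step 10) is assigned by analogy with simpler substrates; if either proves opposite, the mirror-image catalyst is used and nothing else changes.

Step 1
Reactants: 1 2-methylcyclopent-2-en-1-one
Product: 2 6-methyl-1,4-dioxaspiro[4.4]non-6-ene
Conditions: (TMSOCH2)2, TMSOTf (3 mol %), CH2Cl2, −78 to −20 °C; pyridine quench
Reagents that add atoms: 1,2-bis(trimethylsilyloxy)ethane, C[Si](C)(C)OCCO[Si](C)(C)C
Why: Noyori-type ketalisation with the bis-silyl ether masks the future C3 ketone at low temperature and leaves the C4=C5 double bond where it is, which azeotropic acid ketalisation would put at risk.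

Step 2
Reactants: 2 6-methyl-1,4-dioxaspiro[4.4]non-6-ene
Product: 4 (±)-trans-6-methyl-1,4-dioxaspiro[4.4]nonan-7-ol, via alkylborane 3 (not isolated)
Conditions: BH3·THF, THF, 0 to 23 °C; then NaOH (3 M), H2O2 (30 %), 0 °C
Reagents that add atoms: hydrogen peroxide, OO
Why: Hydroboration–oxidation puts boron and then oxygen on the less substituted alkene carbon (future C5) by syn addition, giving the racemic trans alcohol, whose two stereocentres do not matter because C5 becomes sp2 in step 3 and C4 in step 14.

Step 3
Reactants: 4 (±)-trans-6-methyl-1,4-dioxaspiro[4.4]nonan-7-ol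
Product: 5 (±)-6-methyl-1,4-dioxaspiro[4.4]nonan-7-one
Conditions: n-Pr4N[RuO4] (5 mol %), NMO, 4 Å molecular sieves, CH2Cl2, 23 °C
Reagents that add atoms: none
Why: The Ley–Griffith oxidation is neutral and so spares a ketone whose β-ketal oxygen would be expelled under basic conditions.

Step 4
Reactants: 5 (±)-6-methyl-1,4-dioxaspiro[4.4]nonan-7-one; 6 acetaldehyde
Product: 10 (±)-(8E)-8-ethylidene-6-methyl-1,4-dioxaspiro[4.4]nonan-7-one, via lithium enolate 7 (not isolated), via lithium aldolate 8 (not isolated), via mesylate 9 (not isolated)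
Conditions: LiN(i-Pr)2, THF, −78 °C; 6, −78 °C; then MsCl (3 equiv), Et3N (6 equiv), −78 to 23 °C
Reagents that add atoms: none
Why: In this aldol condensation, kinetic deprotonation takes the open CH2 (future C1) rather than the tertiary C4–H beside the ketal, the aldolate is mesylated and eliminated (E1cB) in the same flask, and the ethylidene adopts the (E) geometry with its methyl group turned away from the carbonyl carbon for steric reasons.

Step 5
Reactants: 10 (±)-(8E)-8-ethylidene-6-methyl-1,4-dioxaspiro[4.4]nonan-7-one
Product: 11 (±)-(8E)-8-ethylidene-6-methyl-7-methylidene-1,4-dioxaspiro[4.4]nonane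
Conditions: Ph3PCH3Br, KOt-Bu, THF, 0 °C; then 10, 0 to 23 °C
Reagents that add atoms: methyltriphenylphosphonium bromide, C[P+](c1ccccc1)(c1ccccc1)c1ccccc1.[Br-]
Why: Wittig methylenation of a 2-alkylidenecyclopentanone is the usual entry to 1,2-bis(alkylidene)cyclopentanes, because carbonyl addition of the non-stabilised ylide outruns enolisation at the hindered C4–H and the ethylidene geometry is untouched.

Step 6
Reactants: 12 methyl acetoacetate
Product: 13 methyl 2-diazo-3-oxobutanoate
Conditions: 4-acetamidobenzenesulfonyl azide, Et3N, MeCN, 0 to 23 °C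
Reagents that add atoms: 4-acetamidobenzenesulfonyl azide, CC(=O)Nc1ccc(cc1)S(=O)(=O)N=[N+]=[N-]
Why: This is a Regitz diazo transfer to the doubly activated methylene group of a β-keto ester.

Step 7
Reactants: 13 methyl 2-diazo-3-oxobutanoate
Product: 14 methyl 3-(tert-butyldimethylsilyloxy)-2-diazobut-3-enoate
Conditions: TBSOTf, Et3N, CH2Cl2, 0 °C
Reagents that add atoms: tert-butyldimethylsilyl triflate, CC(C)(C)[Si](C)(C)OS(=O)(=O)C(F)(F)F
Why: Soft enolisation and O-silylation of the acetyl group converts the diazoacetoacetate into the siloxyvinyl diazoacetate and leaves the diazo group intact, which is a routine operation.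

Step 8
Reactants: 11 (±)-(8E)-8-ethylidene-6-methyl-7-methylidene-1,4-dioxaspiro[4.4]nonane; 14 methyl 3-(tert-butyldimethylsilyloxy)-2-diazobut-3-enoate
Product: 16 methyl (10S)-8-(tert-butyldimethylsilyloxy)-3,3-ethylenedioxy-12,13-dinorguaia-1(5),7-dien-11-oate (C4 epimers), via cis-divinylcyclopropane 15 (not isolated)
Conditions: dirhodium tetrakis[(R)-N-phthaloyl-1-adamantylglycinate], Rh2(R-PTAD)4 (1 mol %), 11 (3 equiv), 14 added over 2 h, hexanes, −26 to 23 °C; then toluene, 80 °C; unreacted 11 recovered
Reagents that add atoms: none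
Why: Loss of N2 from 14 at the catalyst gives a donor/acceptor vinylcarbene whose carbene carbon (C7) cyclopropanates the 1,1-disubstituted C5=C6 bond, and the cis-divinylcyclopropane 15 then undergoes a boat-type Cope rearrangement that forms C9–C10, breaks C5–C7 and leaves C7=C8 and C1=C5. This is the tandem cyclopropanation/Cope rearrangement, the established formal (4+3) cycloaddition of vinyldiazoacetates with 1,3-dienes, for which siloxyvinyl diazoacetates and adamantylglycinate catalysts are the usual enantioselective pairing. Ring B closes as a seven-membered ring in the [3,3] step, by C9–C10 bond formation with simultaneous opening of the three-membered ring, after C6–C7 has been made in the cyclopropanation. C10 is the only lasting new stereocentre: the catalyst chooses the diene face that C7 attacks, both new bonds form on that face, and the outward methyl group of the (E)-ethylidene then ends up as (10S). Site selectivity for C5=C6 over the trisubstituted C1=C10 follows from the steric demand of donor/acceptor carbenes, and any trans-divinylcyclopropane should enter the productive manifold on warming because its C5–C7 bond is flanked by two allylic positions and an ester. The C4 centre is racemic and is erased in step 14, so 11 is used in excess: the enantiomer whose methyl group lies opposite the catalyst-preferred face reacts first, and the selectivity at C10 should stay that of the catalyst.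

Step 9
Reactants: 16 methyl (10S)-8-(tert-butyldimethylsilyloxy)-3,3-ethylenedioxy-12,13-dinorguaia-1(5),7-dien-11-oate
Product: 17 methyl (10S)-3,3-ethylenedioxy-8-oxo-12,13-dinorguai-1(5)-en-11-oate (C4 and C7 epimers, keto/enol)
Conditions: n-Bu4NF, AcOH, THF, 0 °C
Reagents that add atoms: none
Why: Buffered fluoride desilylation converts the silyl enol ether into the β-keto ester without touching the ketal or the C1=C5 alkene, and leaves C7 configurationally labile, which step 10 exploits.

Step 10
Reactants: 17 methyl (10S)-3,3-ethylenedioxy-8-oxo-12,13-dinorguai-1(5)-en-11-oate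
Product: 18 methyl (7S,8R,10S)-3,3-ethylenedioxy-8-hydroxy-12,13-dinorguai-1(5)-en-11-oate (C4 epimers)
Conditions: RuCl[(R,R)-TsDPEN](p-cymene) (2 mol %), HCO2H/Et3N (5:2), CH2Cl2, 25 °C
Reagents that add atoms: none
Why: In this Noyori–Ikariya asymmetric transfer hydrogenation with dynamic kinetic resolution the C7 epimers interconvert through the enol, the catalyst reduces the one that lets hydride reach C8 from the α face (opposite the ester and the C10 methyl group), and 2-oxocycloalkanecarboxylates are known to give cis hydroxy esters under these conditions, so C7 (S) and C8 (R) are set together.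

Step 11
Reactants: 18 methyl (7S,8R,10S)-3,3-ethylenedioxy-8-hydroxy-12,13-dinorguai-1(5)-en-11-oate
Product: 20 (7S,8R,10S)-3,3-ethylenedioxyguai-1(5)-ene-8,11-diol (C4 epimers), via methyl ketone 19 (not isolated)
Conditions: MeMgBr (5 equiv), THF, 0 to 23 °C; aq. NH4Cl
Reagents that add atoms: methylmagnesium bromide, C[Mg]Br
Why: Double Grignard addition to the ester builds the C11 carbinol, and the C8 magnesium alkoxide formed first lowers the acidity of C7–H, so the cis relationship should be kept.

Step 12
Reactants: 20 (7S,8R,10S)-3,3-ethylenedioxyguai-1(5)-ene-8,11-diol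
Product: 21 (7S,8R,10S)-3,3-ethylenedioxy-11-hydroxyguai-1(5)-en-8-yl 2-methylpropanoate (C4 epimers)
Conditions: (i-PrCO)2O, Et3N, DMAP (10 mol %), CH2Cl2, 0 to 23 °C
Reagents that add atoms: isobutyric anhydride, CC(C)C(=O)OC(=O)C(C)C
Why: DMAP-catalysed acylation distinguishes the secondary C8 hydroxyl from the tertiary C11 hydroxyl on steric grounds.

Step 13
Reactants: 21 (7S,8R,10S)-3,3-ethylenedioxy-11-hydroxyguai-1(5)-en-8-yl 2-methylpropanoate
Product: 22 (7S,8R,10S)-11-acetoxy-3,3-ethylenedioxyguai-1(5)-en-8-yl 2-methylpropanoate (C4 epimers)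
Conditions: Ac2O (10 equiv), DMAP (0.5 equiv), Et3N, toluene, 50 °C
Reagents that add atoms: acetic anhydride, CC(=O)OC(C)=O
Why: Acetylation by nucleophilic catalysis with DMAP under forcing conditions is the standard esterification of a tertiary alcohol, and it avoids acidic media that would ionise C11 or open the ketal.

Step 14
Reactants: 22 (7S,8R,10S)-11-acetoxy-3,3-ethylenedioxyguai-1(5)-en-8-yl 2-methylpropanoate
Product: 24 (1R,7S,8R,10S)-11-acetoxy-3-oxoguai-4-en-8-yl 2-methylpropanoate (CNP0197994.1), via unconjugated enone 23 (not isolated)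
Conditions: 1 M HCl, THF, 23 °C; then DBU, toluene, 23 to 50 °C
Reagents that add atoms: water, O
Why: Acid hydrolysis of the ketal frees the C3 ketone and base-mediated prototropic migration through the dienolate brings the alkene into conjugation; the C4 methyl group makes the tetrasubstituted C4=C5 enone the thermodynamic sink over the C1=C2 alternative and erases the C4 centre, while C1, γ to the enone and so equilibrating, should settle as (R) with H-1 cis to the C10 methyl group because C2, C14 and C11 can then all be equatorial on a twist-chair ring B.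

**Compound list**
1 | 2-methylcyclopent-2-en-1-one | CC1=CCCC1=O | starting material
2 | 6-methyl-1,4-dioxaspiro[4.4]non-6-ene | CC1=CCCC12OCCO2 | intermediate
3 | (±)-trans-(6-methyl-1,4-dioxaspiro[4.4]nonan-7-yl)borane, racemate, one enantiomer drawn | C[C@@H]1[C@@H](B)CCC12OCCO2 | intermediate
4 | (±)-trans-6-methyl-1,4-dioxaspiro[4.4]nonan-7-ol, racemate, one enantiomer drawn | C[C@@H]1[C@@H](O)CCC12OCCO2 | intermediate
5 | (±)-6-methyl-1,4-dioxaspiro[4.4]nonan-7-one | CC1C(=O)CCC12OCCO2 | intermediate
6 | acetaldehyde | CC=O | starting material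
7 | lithium 6-methyl-1,4-dioxaspiro[4.4]non-7-en-7-olate | CC1C([O-])=CCC12OCCO2.[Li+] | intermediate
8 | lithium 1-(6-methyl-7-oxo-1,4-dioxaspiro[4.4]nonan-8-yl)ethanolate (diastereomers) | CC([O-])C1CC2(OCCO2)C(C)C1=O.[Li+] | intermediate
9 | 1-(6-methyl-7-oxo-1,4-dioxaspiro[4.4]nonan-8-yl)ethyl methanesulfonate (diastereomers) | CC(OS(C)(=O)=O)C1CC2(OCCO2)C(C)C1=O | intermediate
10 | (±)-(8E)-8-ethylidene-6-methyl-1,4-dioxaspiro[4.4]nonan-7-one | C/C=C1\CC2(OCCO2)C(C)C1=O | intermediate
11 | (±)-(8E)-8-ethylidene-6-methyl-7-methylidene-1,4-dioxaspiro[4.4]nonane | C/C=C1\CC2(OCCO2)C(C)C1=C | intermediate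
12 | methyl acetoacetate | CC(=O)CC(=O)OC | starting material
13 | methyl 2-diazo-3-oxobutanoate | COC(=O)C(=[N+]=[N-])C(C)=O | intermediate
14 | methyl 3-(tert-butyldimethylsilyloxy)-2-diazobut-3-enoate | C=C(O[Si](C)(C)C(C)(C)C)C(=[N+]=[N-])C(=O)OC | intermediate
15 | (5S,7S)-cis-divinylcyclopropane: cyclopropane C5–C6–C7 spiro at C5 of ring A, C7 bearing CO2Me and the 1-siloxyvinyl group, the latter on the side of the C1 ethylidene (C4 epimers) | COC(=O)[C@@]1(C(=C)O[Si](C)(C)C(C)(C)C)C[C@@]12C(C)C3(OCCO3)C/C2=C\C | intermediate
16 | methyl (10S)-8-(tert-butyldimethylsilyloxy)-3,3-ethylenedioxy-12,13-dinorguaia-1(5),7-dien-11-oate (C4 epimers) | COC(=O)C1=C(O[Si](C)(C)C(C)(C)C)C[C@H](C)C2=C(C1)C(C)C3(OCCO3)C2 | intermediate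
17 | methyl (10S)-3,3-ethylenedioxy-8-oxo-12,13-dinorguai-1(5)-en-11-oate (C4 and C7 epimers) | COC(=O)C1CC2=C(CC3(OCCO3)C2C)[C@@H](C)CC1=O | intermediate
18 | methyl (7S,8R,10S)-3,3-ethylenedioxy-8-hydroxy-12,13-dinorguai-1(5)-en-11-oate (C4 epimers) | COC(=O)[C@H]1CC2=C(CC3(OCCO3)C2C)[C@@H](C)C[C@H]1O | intermediate
19 | (7S,8R,10S)-3,3-ethylenedioxy-8-hydroxy-13-norguai-1(5)-en-11-one, present as its magnesium alkoxide (C4 epimers) | CC(=O)[C@H]1CC2=C(CC3(OCCO3)C2C)[C@@H](C)C[C@H]1O | intermediate
20 | (7S,8R,10S)-3,3-ethylenedioxyguai-1(5)-ene-8,11-diol (C4 epimers) | CC(C)(O)[C@H]1CC2=C(CC3(OCCO3)C2C)[C@@H](C)C[C@H]1O | intermediate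
21 | (7S,8R,10S)-3,3-ethylenedioxy-11-hydroxyguai-1(5)-en-8-yl 2-methylpropanoate (C4 epimers) | CC(C)(O)[C@H]1CC2=C(CC3(OCCO3)C2C)[C@@H](C)C[C@H]1OC(=O)C(C)C | intermediate
22 | (7S,8R,10S)-11-acetoxy-3,3-ethylenedioxyguai-1(5)-en-8-yl 2-methylpropanoate (C4 epimers) | CC(=O)OC(C)(C)[C@H]1CC2=C(CC3(OCCO3)C2C)[C@@H](C)C[C@H]1OC(=O)C(C)C | intermediate
23 | (7S,8R,10S)-11-acetoxy-3-oxoguai-1(5)-en-8-yl 2-methylpropanoate (C4 epimers) | CC(=O)OC(C)(C)[C@H]1CC2=C(CC(=O)C2C)[C@@H](C)C[C@H]1OC(=O)C(C)C | intermediate
24 | (1R,7S,8R,10S)-11-acetoxy-3-oxoguai-4-en-8-yl 2-methylpropanoate | CC(=O)OC(C)(C)[C@H]1CC2=C(C)C(=O)C[C@@H]2[C@@H](C)C[C@H]1OC(=O)C(C)C | target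

Total step count: 14. Longest linear sequence: 12 steps (steps 1–5 and 8–14).

**Steps most likely to fail**

Step 8. Catalyst control may be lost. In one enantiomer of the racemic diene the C4 methyl group shields the face the catalyst prefers, so face selection at C10 can erode as the matched enantiomer is used up. The hindered C5=C6 bond may also react slowly. The fallback removes the mismatch before the diene is made and sets out from racemic alcohol 4.
- Acylation with vinyl acetate and Candida antarctica lipase B is a kinetic resolution. The (7R) carbinol is the fast-reacting one by the empirical rule for lipase acylation of secondary alcohols, so this should give the (6S,7R)-acetate F1.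
- Methanolysis (K2CO3, MeOH) then gives the (6S,7R)-alcohol F2.
- The conditions of steps 3, 4 and 5 lead through the (6S)-ketone F3 and the (6S,8E)-enone F4 to the (6S,8E)-diene F5, whose C4 methyl group points to the α face.
- F5 and 14 are combined in equimolar amounts under the conditions of step 8. Substrate and catalyst bias now reinforce each other, and the route is rejoined at 16 as a single C4 epimer.

Step 10. The catalyst may discriminate poorly between the two alkyl-type flanks of the C8 ketone, which would mean poor facial selectivity or leakage to the trans hydroxy ester. The fallback separates the two stereochemical tasks and sets out from 17.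
- Hydrogenation with dynamic kinetic resolution (RuCl2[(S)-BINAP], H2, CH2Cl2, 50 °C) is known to be trans-selective for 2-oxocycloalkanecarboxylates. It fixes C7 correctly in the (7S,8S,10S)-trans hydroxy ester F6.
- MeMgBr converts F6 into the (7S,8S,10S)-trans diol F7.
- Dess–Martin periodinane oxidises only the secondary alcohol, giving the (7R,10S)-β-hydroxy ketone F8.
- LiBH(s-Bu)3 (THF, −78 °C) should deliver hydride from the face opposite the bulky C7 side chain, giving the cis diol. The route is rejoined at 20.

Step 13. Acylation of the crowded tertiary alcohol may be sluggish, which gives time for migration of the isobutyryl group from O8 to O11 or for elimination at C11. The fallback reverses the order of the two acylations and sets out from diol 20.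
- Trimethyl orthoacetate and pyridinium tosylate should give the six-membered cyclic orthoacetate F9.
- Mild aqueous acetic acid opens F9 with release of the less hindered, better leaving secondary oxygen, which should leave the acetyl group on O11 in the 11-acetoxy-8-ol F10.
- Isobutyric anhydride with DMAP then acylates the free C8 hydroxyl. The route is rejoined at 22.

**Further compounds**
F1 | step 8 | (6S,7R)-6-methyl-1,4-dioxaspiro[4.4]nonan-7-yl acetate | C[C@H]1[C@H](OC(C)=O)CCC12OCCO2
F2 | step 8 | (6S,7R)-6-methyl-1,4-dioxaspiro[4.4]nonan-7-ol | C[C@H]1[C@H](O)CCC12OCCO2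
F3 | step 8 | (6S)-6-methyl-1,4-dioxaspiro[4.4]nonan-7-one | C[C@H]1C(=O)CCC12OCCO2
F4 | step 8 | (6S,8E)-8-ethylidene-6-methyl-1,4-dioxaspiro[4.4]nonan-7-one | C/C=C1\CC2(OCCO2)[C@@H](C)C1=O
F5 | step 8 | (6S,8E)-8-ethylidene-6-methyl-7-methylidene-1,4-dioxaspiro[4.4]nonane | C/C=C1\CC2(OCCO2)[C@@H](C)C1=C
F6 | step 10 | methyl (7S,8S,10S)-3,3-ethylenedioxy-8-hydroxy-12,13-dinorguai-1(5)-en-11-oate (C4 epimers) | COC(=O)[C@H]1CC2=C(CC3(OCCO3)C2C)[C@@H](C)C[C@@H]1O
F7 | step 10 | (7S,8S,10S)-3,3-ethylenedioxyguai-1(5)-ene-8,11-diol (C4 epimers) | CC(C)(O)[C@H]1CC2=C(CC3(OCCO3)C2C)[C@@H](C)C[C@@H]1O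
F8 | step 10 | (7R,10S)-3,3-ethylenedioxy-11-hydroxyguai-1(5)-en-8-one (C4 epimers) | CC(C)(O)[C@H]1CC2=C(CC3(OCCO3)C2C)[C@@H](C)CC1=O
F9 | step 13 | cyclic 8,11-O-(1-methoxyethylidene) orthoacetate of diol 20 (epimers at C4 and at the orthoester carbon) | CC1(C)OC(C)(OC)O[C@@H]2C[C@H](C)C3=C(C[C@H]12)C(C)C4(OCCO4)C3
F10 | step 13 | (7S,8R,10S)-11-acetoxy-3,3-ethylenedioxyguai-1(5)-en-8-ol (C4 epimers) | CC(=O)OC(C)(C)[C@H]1CC2=C(CC3(OCCO3)C2C)[C@@H](C)C[C@H]1O
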